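Ring A is cut retrosynthetically in this order: the palmitate C–O bond, then the CH2OH (traced to a methyl ester) and the ring-B phenol (traced to its benzyl ether), then the ring-A bond between the ester-bearing and the aryloxy-bearing carbon.
That ring cut rests on one feature: ring A has oxygen on C2, C3 and C5 and a carboxyl carbon on C1 (benzoate numbering), the pattern of a 2,4,6-tricarbonyl heptanoate whose C7 already holds the ring-B oxygen and whose C4 oxygen is already a methyl enol ether.
The chain is cut at C5–C6 (γ-dienolate plus aryloxyacetyl N-methoxy-N-methylamide), at C2–C3 (oxalylation of 2-methoxypropene) and at the aryl O–CH2 bond (alkylation of mono-benzylated orcinol).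
Forward: ring B is bought as orcinol, the C6–C7 and C1–C5 pieces are joined, ring A is closed and aromatised in one operation, then debenzylation, ester reduction and enzymatic palmitoylation follow.
Stereochemistry: the target has no stereocentre and no configured double bond, so it is one achiral compound and nothing has to be set; the two centres of the transient aldol vanish on aromatisation.

Key step: step 5

Remark on the chemistry: C1–C7 in the steps mean the heptenoate chain of the open-chain precursor (C1 ester carbon, C2 ketone, C4 methoxy-bearing carbon, C6 ketone, C7 aryloxy-bearing carbon). The enol ether is built from 2-methoxypropene because O-methylation of methyl 2,4-dioxopentanoate would be expected to occur at the more electrophilic C2 carbonyl and misplace the methoxy group.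

Step 1
Reactants: 1 orcinol (5-methylbenzene-1,3-diol)
Product: 2 3-(benzyloxy)-5-methylphenol
Conditions: BnBr (0.5 equiv), K2CO3, acetone, reflux; 1 in twofold excess, recovered
Reagents that add atoms: benzyl bromide, BrCc1ccccc1
Why: Williamson etherification of one of two equivalent phenols, in which the excess of diol should hold bis-benzylation down and the mono-ether is separable from diol and bis-ether by acidity and polarity.

Step 2
Reactants: 2 3-(benzyloxy)-5-methylphenol; 3 2-chloro-N-methoxy-N-methylacetamide
Product: 4 2-[3-(benzyloxy)-5-methylphenoxy]-N-methoxy-N-methylacetamide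
Conditions: K2CO3, NaI (cat.), MeCN, 70 °C
Reagents that add atoms: none
Why: Williamson O-alkylation of the phenoxide by an α-chloroamide (iodide-assisted SN2), a standard entry to aryloxyacetyl N-methoxy-N-methylamides under conditions to which the benzyl ether and the amide are inert.

Step 3
Reactants: 5 2-methoxypropene; 6 methyl chlorooxoacetate
Product: 7 methyl (E)-4-methoxy-2-oxopent-3-enoate
Conditions: pyridine, CH2Cl2, 0 °C → rt
Reagents that add atoms: none
Why: C-acylation of an enol ether by an acid chloride (the oxalyl variant of the β-acylation of vinyl ethers), in which the terminal CH2 of 5 attacks 6, pyridine removes a proton from the oxocarbenium ion and the push–pull enone should settle as the E isomer with the methoxy group fixed on C4.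

Step 4
Reactants: 7 methyl (E)-4-methoxy-2-oxopent-3-enoate; 4 2-[3-(benzyloxy)-5-methylphenoxy]-N-methoxy-N-methylacetamide
Product: 10 methyl (E)-7-[3-(benzyloxy)-5-methylphenoxy]-4-methoxy-2,6-dioxohept-3-enoate, via lithium dienolate 8 (not isolated), via tetrahedral lithium adduct 9 (not isolated)
Conditions: LiHMDS (1.5 equiv), 7 (1.6 equiv), THF, −78 °C; then 4 (1.0 equiv), −78 → −30 °C; AcOH, −78 °C
Reagents that add atoms: none
Why: Vinylogous Claisen-type acylation, in which 7 has no α′-hydrogen so LiHMDS can only take a γ-hydrogen from the C5 methyl, the 4-methoxy dienolate reacts at its terminal carbon as the γ-dienolates of 3-methoxycrotonates and dioxinones do, and the N-methoxy-N-methylamide holds the adduct as chelate 9 until the acid quench so that neither O-acylation nor proton transfer from the more acidic product can interfere.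

Step 5
Reactants: 10 methyl (E)-7-[3-(benzyloxy)-5-methylphenoxy]-4-methoxy-2,6-dioxohept-3-enoate
Product: 13 methyl 2-[3-(benzyloxy)-5-methylphenoxy]-3-hydroxy-5-methoxybenzoate, via cyclic aldol 11 (not isolated), via cyclohexadienone 12 (not isolated)
Conditions: NaOMe (2 equiv), MeOH, 3 Å MS, 0 °C → rt; AcOH
Reagents that add atoms: none
Why: Methoxide equilibrates the chain among its enolates; the minor C7 enolate (α to the C6 ketone and acidified by the aryloxy group) adds to the C2 keto carbonyl, the most electrophilic centre because of the neighbouring ester, and aldol 11 loses water by E1cB through the same C7 position to give dienone 12, which tautomerises irreversibly to the phenol. The closest known reaction type is the base-induced aldol cyclisation–aromatisation of open-chain β-polycarbonyl compounds (heptane-2,4,6-trione to orcinol, 3,5,7-triketo esters to resorcylates). Ring A closes in a 6-(enolendo)-exo-trig mode, since both C6 and C7 of the enolate end up in the ring. No stereocentre remains, because the two created in 11 are erased on aromatisation. The selectivity needed is C7→C2 attack over the alternatives: the more acidic C5 can only reach the ester carbonyl (five-membered Dieckmann closure) or give O-bridged hemiketals, all reversible and unable to aromatise, no γ-pyrone can form because the C4 oxygen is locked as a methyl ether, and the C3=C4 geometry is not critical since reversible C5 deprotonation lets the enol ether rotate until C2 and C5 are cis. Sodium methoxide in methanol matches both the methyl ester and the methyl enol ether, so exchange at either site is degenerate.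

Step 6
Reactants: 13 methyl 2-[3-(benzyloxy)-5-methylphenoxy]-3-hydroxy-5-methoxybenzoate
Product: 14 methyl 3-hydroxy-2-(3-hydroxy-5-methylphenoxy)-5-methoxybenzoate
Conditions: H2 (1 atm), 10% Pd/C, EtOAc–MeOH, rt
Reagents that add atoms: none
Why: Catalytic hydrogenolysis of a benzyl aryl ether leaves the diaryl ether, methyl ester and methoxy group untouched, and it is placed here because the benzylic palmitate of the target would not survive these conditions.

Step 7
Reactants: 14 methyl 3-hydroxy-2-(3-hydroxy-5-methylphenoxy)-5-methoxybenzoate
Product: 15 2-(3-hydroxy-5-methylphenoxy)-3-(hydroxymethyl)-5-methoxyphenol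
Conditions: LiAlH4 (4 equiv), THF, 0 → 50 °C; aq. Rochelle salt work-up
Reagents that add atoms: none
Why: Hydride reduction of a methyl benzoate to the benzylic alcohol, in which the two phenols only consume hydride as phenoxides and, with the hydroxymethyl group meta to the ring-A hydroxyl, no quinone methide can form on work-up.

Step 8
Reactants: 15 2-(3-hydroxy-5-methylphenoxy)-3-(hydroxymethyl)-5-methoxyphenol; 16 vinyl palmitate
Product: 17 betaethrin H, [3-hydroxy-2-(3-hydroxy-5-methylphenoxy)-5-methoxyphenyl]methyl hexadecanoate
Conditions: Novozym 435 (immobilised Candida antarctica lipase B), 16 (3 equiv), MTBE–THF, 45 °C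
Reagents that add atoms: none
Why: Lipase-catalysed transesterification with an enol ester, in which the enzyme acylates primary alcohols far faster than phenols and tautomerisation of the released vinyl alcohol to acetaldehyde makes the acyl transfer irreversible.

Compound list
1 | orcinol (5-methylbenzene-1,3-diol) | Cc1cc(O)cc(O)c1 | starting material
2 | 3-(benzyloxy)-5-methylphenol | Cc1cc(O)cc(OCc2ccccc2)c1 | intermediate
3 | 2-chloro-N-methoxy-N-methylacetamide | CON(C)C(=O)CCl | starting material
4 | 2-[3-(benzyloxy)-5-methylphenoxy]-N-methoxy-N-methylacetamide | CON(C)C(=O)COc1cc(C)cc(OCc2ccccc2)c1 | intermediate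
5 | 2-methoxypropene | COC(C)=C | starting material
6 | methyl chlorooxoacetate | COC(=O)C(=O)Cl | starting material
7 | methyl (E)-4-methoxy-2-oxopent-3-enoate | COC(=O)C(=O)/C=C(/OC)C | intermediate
8 | lithium (2Z)-1,4-dimethoxy-1-oxopenta-2,4-dien-2-olate (γ-dienolate of 7; Z drawn as expected, geometry without consequence; not isolated) | [Li+].COC(=O)/C([O-])=C/C(OC)=C | intermediate
9 | lithium (4E)-1-[3-(benzyloxy)-5-methylphenoxy]-4,7-dimethoxy-2-[methoxy(methyl)amino]-6,7-dioxohept-4-en-2-olate (racemic chelated adduct; not isolated) | [Li+].COC(=O)C(=O)/C=C(/OC)CC([O-])(COc1cc(C)cc(OCc2ccccc2)c1)N(C)OC | intermediate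
10 | methyl (E)-7-[3-(benzyloxy)-5-methylphenoxy]-4-methoxy-2,6-dioxohept-3-enoate | COC(=O)C(=O)/C=C(/OC)CC(=O)COc1cc(C)cc(OCc2ccccc2)c1 | intermediate
11 | methyl 6-[3-(benzyloxy)-5-methylphenoxy]-1-hydroxy-3-methoxy-5-oxocyclohex-2-ene-1-carboxylate (racemic, both relative configurations; not isolated) | COC(=O)C1(O)C=C(OC)CC(=O)C1Oc1cc(C)cc(OCc2ccccc2)c1 | intermediate
12 | methyl 2-[3-(benzyloxy)-5-methylphenoxy]-5-methoxy-3-oxocyclohexa-1,5-diene-1-carboxylate (not isolated) | COC(=O)C1=C(Oc2cc(C)cc(OCc3ccccc3)c2)C(=O)CC(OC)=C1 | intermediate
13 | methyl 2-[3-(benzyloxy)-5-methylphenoxy]-3-hydroxy-5-methoxybenzoate | COC(=O)c1cc(OC)cc(O)c1Oc1cc(C)cc(OCc2ccccc2)c1 | intermediate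
14 | methyl 3-hydroxy-2-(3-hydroxy-5-methylphenoxy)-5-methoxybenzoate | COC(=O)c1cc(OC)cc(O)c1Oc1cc(C)cc(O)c1 | intermediate
15 | 2-(3-hydroxy-5-methylphenoxy)-3-(hydroxymethyl)-5-methoxyphenol | OCc1cc(OC)cc(O)c1Oc1cc(C)cc(O)c1 | intermediate
16 | vinyl palmitate (ethenyl hexadecanoate) | CCCCCCCCCCCCCCCC(=O)OC=C | starting material
17 | betaethrin H, [3-hydroxy-2-(3-hydroxy-5-methylphenoxy)-5-methoxyphenyl]methyl hexadecanoate (achiral) | CCCCCCCCCCCCCCCC(=O)OCc1cc(OC)cc(O)c1Oc1cc(C)cc(O)c1 | target

Total step count: 8. Longest linear sequence: 7 steps (1, 2, 4, 5, 6, 7, 8 from orcinol); step 3 is a one-step side branch.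

Steps most likely to fail

Step 4. The dienolate may condense with the keto group of not-yet-deprotonated 7 while it is being formed, or add too slowly to the amide so that attack through the α-carbon competes. The fallback sets out from 7 and 4 and rejoins the route at 10. Compound 7 would be silylated under soft enolisation (TMSOTf, Et3N, Et2O, 0 °C) to the silyl dienol ether methyl (2Z)-4-methoxy-2-[(trimethylsilyl)oxy]penta-2,4-dienoate F1. Amide 4 would be reduced (DIBAL-H, THF, −78 °C) to 2-[3-(benzyloxy)-5-methylphenoxy]acetaldehyde F2. A vinylogous Mukaiyama aldol addition (BF3·OEt2, CH2Cl2, −78 °C) should join the terminal carbon of the diene to the aldehyde and give racemic methyl (E)-7-[3-(benzyloxy)-5-methylphenoxy]-6-hydroxy-4-methoxy-2-oxohept-3-enoate F3. Dess–Martin oxidation (NaHCO3, CH2Cl2, 0 °C) of the secondary alcohol would then give 10. No strong base is involved at any point.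

Step 5. The chain may rest as its C5-centred vinylogous diketonate so that enolisation at C7 is too slow, and retro-Claisen cleavage of the C5–C6 bond by methoxide may take over on warming. The fallback sets out from 10 and rejoins the route at 13, replacing the ionic closure by a pericyclic one. Exhaustive soft enolisation (TBSOTf, Et3N, CH2Cl2, 0 °C → rt) should give the trienol ether methyl 7-[3-(benzyloxy)-5-methylphenoxy]-2,6-bis[(tert-butyldimethylsilyl)oxy]-4-methoxyhepta-2,4,6-trienoate F4. The first silylation consumes the C5 hydrogen, so the second can only enolise C6 towards C7. Heating (toluene, 110 °C) should bring about thermal 6π-electrocyclisation to methyl 6-[3-(benzyloxy)-5-methylphenoxy]-1,5-bis[(tert-butyldimethylsilyl)oxy]-3-methoxycyclohexa-2,4-diene-1-carboxylate F5. This loses silanol across the new bond to give the aryl silyl ether methyl 2-[3-(benzyloxy)-5-methylphenoxy]-3-[(tert-butyldimethylsilyl)oxy]-5-methoxybenzoate F6. TBAF buffered with AcOH (THF, 0 °C) would free phenol 13.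

Step 8. Enzymatic acyl transfer may be slow because the ortho-aryloxy group crowds the benzylic alcohol, which would let acylation of a phenol compete over long reaction times. The fallback sets out from 15 and ends at 17. It is a Mitsunobu esterification with palmitic acid (PPh3, DIAD, THF, 0 °C), which activates the alcohol instead of the acyl donor. Only the carboxylic acid is acidic enough to act as the pronucleophile, so the phenols should stay free. It makes no compound outside the list (F0).

Further compounds
F1 | step 4 | methyl (2Z)-4-methoxy-2-[(trimethylsilyl)oxy]penta-2,4-dienoate | COC(=O)/C(O[Si](C)(C)C)=C/C(OC)=C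
F2 | step 4 | 2-[3-(benzyloxy)-5-methylphenoxy]acetaldehyde | O=CCOc1cc(C)cc(OCc2ccccc2)c1
F3 | step 4 | methyl (E)-7-[3-(benzyloxy)-5-methylphenoxy]-6-hydroxy-4-methoxy-2-oxohept-3-enoate (racemic) | COC(=O)C(=O)/C=C(/OC)CC(O)COc1cc(C)cc(OCc2ccccc2)c1
F4 | step 5 | methyl 7-[3-(benzyloxy)-5-methylphenoxy]-2,6-bis[(tert-butyldimethylsilyl)oxy]-4-methoxyhepta-2,4,6-trienoate (mixture of alkene isomers) | COC(=O)C(O[Si](C)(C)C(C)(C)C)=CC(OC)=CC(O[Si](C)(C)C(C)(C)C)=COc1cc(C)cc(OCc2ccccc2)c1
F5 | step 5 | methyl 6-[3-(benzyloxy)-5-methylphenoxy]-1,5-bis[(tert-butyldimethylsilyl)oxy]-3-methoxycyclohexa-2,4-diene-1-carboxylate (racemic, both relative configurations) | COC(=O)C1(O[Si](C)(C)C(C)(C)C)C=C(OC)C=C(O[Si](C)(C)C(C)(C)C)C1Oc1cc(C)cc(OCc2ccccc2)c1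
F6 | step 5 | methyl 2-[3-(benzyloxy)-5-methylphenoxy]-3-[(tert-butyldimethylsilyl)oxy]-5-methoxybenzoate | COC(=O)c1cc(OC)cc(O[Si](C)(C)C(C)(C)C)c1Oc1cc(C)cc(OCc2ccccc2)c1
F0 | step 8 | none | none
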